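Start from what is left in Tuesday's flask: single ring reads 60.4% at 3.00 min, level with 60.4% at 2.00 min. That plateau is a ledger of how the charge was split.

| flask | starting material | remark | time |
|---|---|---|---|
| Tuesday's | 0.17 M | run made earlier |  |
| Friday's | 2.7 M | run made earlier |  |
| dusk | 0.25 M |  | 4.0 min |
| midnight | 0.30 M |  | 4.0 min |
| dawn | 2.0 M |  | 4.0 min |
| autumn | 1.0 M |  | 4.0 min |
| winter | 0.50 M |  | 4.0 min |
| noon | 0.12 M |  | 4.0 min |

| run | time / min | single ring / % | open dimer / % | open trimer / % |
|---|---|---|---|---|
| Tuesday's | 0.250 | 46.0 | 25.1 | 1.0 |
| Tuesday's | 0.667 | 58.0 | 12.1 | 1.8 |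
| Tuesday's | 1.33 | 59.6 | 3.3 | 1.9 |
| Tuesday's | 2.00 | 60.4 | 0.1 | 0.3 |
| Tuesday's | 3.00 | 60.4 | 0 | 1.5 |
| Friday's | 0.250 | 12.0 | 48.3 | 9.7 |
| Friday's | 0.667 | 11.9 | 21.9 | 10.7 |
| Friday's | 1.33 | 12.3 | 5.8 | 10.2 |
| Friday's | 2.00 | 12.0 | 2.6 | 10.0 |
| Friday's | 3.00 | 12.3 | 0.1 | 11.5 |

(readings scatter by 0.5 percentage points)

- percentages count the starting material that a species holds: one open dimer or ring dimer or side product counts as two
- percentages count the starting material that a species holds: one open trimer counts as three

* the flasks put in order of share of single ring in all that became single ring or open dimer or open trimer or ring dimer or side product, best first, at 4.0 min (dusk / midnight / dawn / autumn / winter / noon)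
* the same order at 12 s (dusk / midnight / dawn / autumn / winter / noon)
* the share of single ring in all that became single ring or open dimer or open trimer or ring dimer or side product of the flask you put first, at 4.0 min
* the share of single ring in all that became single ring or open dimer or open trimer or ring dimer or side product of the flask you put last, at 4.0 min

Build the flask up. Let m be the fraction of the charge still starting material (the limiting reagent) and p the fraction become single ring. With ring closure as the one step, dp = −dm, so p ends at 1.

Add dimerisation. Suppose it is second order: against closure it then grows as b·m, where b, a selectivity factor, is the charge over a concentration a. The balance becomes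

dp/dm = −1/(1 + b·m), so p = ln(1 + b)/b.

Newton's method on Tuesday's plateau gives

b = 1.31, 1.58, 1.55.

So Tuesday's reading puts the crossover concentration, at which closure and dimerisation use starting material equally, at 0.110 M, and the scatter of that plateau stays in it.

Add the rest. Friday's readings of open dimer fall with a time constant of about 0.510 min, shorter than 4.0 min, while its single ring reads level. Friday's open trimer reads 11.5% at 3.00 min. For Friday's flask the formula gives 13.2%, and the reading of 12.3% is 0.934 of that.

My reckoning: noon, the smallest charge, gets 67.6%. Dawn, the largest, gets 16.2%, or 15.1% with Friday's factor.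

The forecast: noon > dusk > midnight > winter > autumn > dawn at 4.0 min, noon > dusk > midnight > winter > autumn > dawn at 12 s, top 67.5%, low 15.5%. For the early reading it takes the share as “the average selectivity over the concentrations already passed”.

The flasks give noon > dusk > midnight > winter > autumn > dawn at 4.0 min and noon > dusk > midnight > winter > autumn > dawn at 12 s, with top 67.4% and low 15.2%.

    starting material → single ring (k = 0.0780 s⁻¹)
    starting material + open dimer → open trimer (k = 0.0320 L mol⁻¹ s⁻¹)
    2 starting material → open dimer (k = 0.350 L mol⁻¹ s⁻¹)
    open dimer → ring dimer (k = 0.0330 s⁻¹)
    starting material + single ring → side product (k = 0.00440 L mol⁻¹ s⁻¹)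

Noon has come to rest as far as the share goes: at 4.00 min it holds 0% starting material and 0.0134% open dimer, and at 40.0 min open dimer stands at 0% and the share at 67.4%. Dawn's share likewise stays at 15.2%. The plain formula sits 0.20 percentage points above noon, with 0.801% open trimer, and 1 point above dawn, with 9.29%.

Take noon's flask with 0.072 M: the crossover concentration gives b = 0.656 and p = 76.9%. The computed share is 76.8%.

Readings and results are simulated for an exercise.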